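**Retrosynthetic overview**
- The oxirane and its CH2OAc arm come from an enantioselective acylative ring contraction of a prochiral 3-aryloxetan-3-ol: the oxetane oxygen becomes the acetate oxygen and the tertiary OH becomes the epoxide oxygen. This is the last step and sets the only new stereocentre.
- The aryl angelate comes from the phenol and angelic acid; the benzylic ester comes from the benzylic alcohol and (R)-2-methylbutanoic acid, whose stereocentre is bought.
- The phenol/benzylic alcohol/oxetanol triol comes from acetal-protected 2,5-dibromophenol by two Br/Li exchanges: the ortho C–Li adds to oxetan-3-one, then the para C–Li adds to formaldehyde.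
- 2,5-Dibromophenol comes from 1,4-dibromobenzene by ortho-lithiation, borylation and oxidation.
- Ring order: the benzene ring is bought; the oxetane ring is bought in oxetan-3-one and attached in step 3; the oxirane is formed last, from the oxetane.

Assumption: the sense of induction of the squaramide catalyst in step 6 has to be fixed by experiment, and the enantiomer that gives (S)-18 is used. SQ = 3-{[3,5-bis(trifluoromethyl)phenyl]amino}-4-({3,3-dimethyl-1-oxo-1-[2-(phenanthren-9-yl)pyrrolidin-1-yl]butan-2-yl}amino)cyclobut-3-ene-1,2-dione (the unlike diastereomer).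

Step 1
Reactants: 1 1,4-dibromobenzene
Product: 4 2,5-dibromophenol, via (2,5-dibromophenyl)lithium 2 (not isolated), via lithium aryltrimethoxyborate 3 (not isolated)
Conditions: LiN(iPr)2, THF, −78 °C; B(OMe)3, −78 °C → rt; 30% H2O2, AcOH, 0 °C → rt
Reagents that add atoms: hydrogen peroxide, OO
Why: Bromine-directed ortho-lithiation of the symmetric arene (all four ring hydrogens are equivalent, so only one aryllithium can form), borylation, then boronate oxidation with aryl migration from boron to oxygen gives the phenol.

Step 2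
Reactants: 4 2,5-dibromophenol
Product: 5 1,4-dibromo-2-(1-ethoxyethoxy)benzene (racemic at the acetal carbon, which is removed in step 3)
Conditions: ethyl vinyl ether, PPTS (5 mol %), CH2Cl2, rt
Reagents that add atoms: ethyl vinyl ether, C=COCC
Why: Acid-catalysed addition of the phenol O–H across the enol ether (1-ethoxyethyl acetal protection) has no by-product and masks the acidic proton for the organolithium chemistry.

Step 3
Reactants: 5 1,4-dibromo-2-(1-ethoxyethoxy)benzene; 6 oxetan-3-one; 7 formaldehyde
Product: 12 3-[2-hydroxy-4-(hydroxymethyl)phenyl]oxetan-3-ol, via 2-lithio aryl ether 8 (not isolated), via bromo oxetanolate 9 (not isolated), via 4-lithio oxetanolate 10 (not isolated), via ethoxyethyl diol 11 (not isolated)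
Conditions: n-BuLi (1.05 equiv), THF, −78 °C; 6; n-BuLi (1.2 equiv), −78 °C; CH2O gas (from cracked paraformaldehyde), −78 → 0 °C; H2O; then PPTS (10 mol %), MeOH, rt
Reagents that add atoms: none
Why: Two sequential bromine–lithium exchanges: the bromine ortho to the acetal oxygen exchanges first (inductive and chelation control) and the aryllithium adds to the ketone of 6, the second aryllithium is trapped by formaldehyde (1,2-additions), and acid-catalysed transacetalisation in methanol removes the ethoxyethyl group; no stereocentre is formed.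

Step 4
Reactants: 12 3-[2-hydroxy-4-(hydroxymethyl)phenyl]oxetan-3-ol; 13 (2R)-2-methylbutanoic acid
Product: 14 [3-hydroxy-4-(3-hydroxyoxetan-3-yl)phenyl]methyl (2R)-2-methylbutanoate
Conditions: PPh3, DIAD, THF, 0 °C → rt
Reagents that add atoms: none
Why: Mitsunobu esterification: only the primary benzylic alcohol forms an alkoxyphosphonium ion (the tertiary alcohol is too hindered, the phenol is not activated) and the carboxylate, far more acidic than the phenol, is the nucleophile; the stereocentre of 13 is remote from the reacting atoms and stays (R).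

Step 5
Reactants: 14 [3-hydroxy-4-(3-hydroxyoxetan-3-yl)phenyl]methyl (2R)-2-methylbutanoate; 15 angelic acid ((2Z)-2-methylbut-2-enoic acid)
Product: 17 2-(3-hydroxyoxetan-3-yl)-5-{[(2R)-2-methylbutanoyl]oxymethyl}phenyl (2Z)-2-methylbut-2-enoate, via angelic mixed anhydride 16 (not isolated)
Conditions: 15, 2,4,6-trichlorobenzoyl chloride, Et3N, toluene, rt; then 14, rt → 40 °C (no DMAP)
Reagents that add atoms: none
Why: Yamaguchi mixed-anhydride esterification: the phenol, the only acidic and unhindered OH left, attacks the less shielded angeloyl carbonyl of 16, and leaving out DMAP avoids Z to E isomerisation to the tiglate.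

Step 6
Reactants: 17 2-(3-hydroxyoxetan-3-yl)-5-{[(2R)-2-methylbutanoyl]oxymethyl}phenyl (2Z)-2-methylbut-2-enoate
Product: 19 2-[(2R)-2-(acetoxymethyl)oxiran-2-yl]-5-{[(2R)-2-methylbutanoyl]oxymethyl}phenyl (2Z)-2-methylbut-2-enoate (CNP0256757.1), via (S)-bromohydrin acetate 18 (not isolated)
Conditions: AcBr (1.05 equiv), squaramide SQ (5 mol %), t-BuOMe, −78 °C; then Cs2CO3, MeCN, 0 °C
Reagents that add atoms: acetyl bromide, CC(=O)Br
Why: Proposed new method: enantioselective acylative ring contraction of a prochiral 3-aryloxetan-3-ol. The squaramide N–H pair binds the bromide of AcBr and promotes O-acetylation of the Lewis-basic oxetane oxygen; in the chiral O-acetyloxetanium/squaramide-bound bromide ion pair, bromide opens one of the two enantiotopic CH2–O bonds by SN2, which fixes the quaternary carbinol centre as (S) in 18 and turns the ring oxygen into the acetate oxygen. Cs2CO3 then closes the tertiary alkoxide onto CH2Br (3-exo-tet, expected to outrun acyl migration, and not reversible because the other oxygen is capped as acetate), so the four-membered ring has contracted to the oxirane; the stereocentre is not touched in the closure and is (R) in 19 only through the priority rules. Closest known reaction types: hydrogen-bond-donor- and chiral-phosphoric-acid-catalysed desymmetrising openings of 3-substituted oxetanes with Me3SiBr or HCl, opening of cyclic ethers by acyl halides, and halohydrin-to-epoxide closure; new are the acyl bromide as electrophile and bromide source in the asymmetric opening, the free tertiary OH on the substrate, and the telescoped net four-to-three contraction.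

**Compound list**
1 | 1,4-dibromobenzene | Brc1ccc(Br)cc1 | starting material
2 | (2,5-dibromophenyl)lithium | [Li]c1cc(Br)ccc1Br | intermediate
3 | lithium (2,5-dibromophenyl)trimethoxyborate | [Li+].CO[B-](OC)(OC)c1cc(Br)ccc1Br | intermediate
4 | 2,5-dibromophenol | Oc1cc(Br)ccc1Br | intermediate
5 | 1,4-dibromo-2-(1-ethoxyethoxy)benzene (racemic acetal carbon) | CCOC(C)Oc1cc(Br)ccc1Br | intermediate
6 | oxetan-3-one | O=C1COC1 | starting material
7 | formaldehyde | C=O | starting material
8 | [4-bromo-2-(1-ethoxyethoxy)phenyl]lithium | CCOC(C)Oc1cc(Br)ccc1[Li] | intermediate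
9 | lithium 3-[4-bromo-2-(1-ethoxyethoxy)phenyl]oxetan-3-olate | CCOC(C)Oc1cc(Br)ccc1C1(O[Li])COC1 | intermediate
10 | lithium 3-[2-(1-ethoxyethoxy)-4-lithiophenyl]oxetan-3-olate | CCOC(C)Oc1cc([Li])ccc1C1(O[Li])COC1 | intermediate
11 | 3-[2-(1-ethoxyethoxy)-4-(hydroxymethyl)phenyl]oxetan-3-ol (racemic acetal carbon) | CCOC(C)Oc1cc(CO)ccc1C1(O)COC1 | intermediate
12 | 3-[2-hydroxy-4-(hydroxymethyl)phenyl]oxetan-3-ol | OCc1ccc(C2(O)COC2)c(O)c1 | intermediate
13 | (2R)-2-methylbutanoic acid | CC[C@@H](C)C(=O)O | starting material
14 | [3-hydroxy-4-(3-hydroxyoxetan-3-yl)phenyl]methyl (2R)-2-methylbutanoate | CC[C@@H](C)C(=O)OCc1ccc(C2(O)COC2)c(O)c1 | intermediate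
15 | angelic acid, (2Z)-2-methylbut-2-enoic acid | C/C=C(/C)C(=O)O | starting material
16 | (2Z)-2-methylbut-2-enoic 2,4,6-trichlorobenzoic anhydride | C/C=C(/C)C(=O)OC(=O)c1c(Cl)cc(Cl)cc1Cl | intermediate
17 | 2-(3-hydroxyoxetan-3-yl)-5-{[(2R)-2-methylbutanoyl]oxymethyl}phenyl (2Z)-2-methylbut-2-enoate | C/C=C(/C)C(=O)Oc1cc(COC(=O)[C@H](C)CC)ccc1C1(O)COC1 | intermediate
18 | 2-[(2S)-1-acetoxy-3-bromo-2-hydroxypropan-2-yl]-5-{[(2R)-2-methylbutanoyl]oxymethyl}phenyl (2Z)-2-methylbut-2-enoate | C/C=C(/C)C(=O)Oc1cc(COC(=O)[C@H](C)CC)ccc1[C@](O)(COC(C)=O)CBr | intermediate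
19 | 2-[(2R)-2-(acetoxymethyl)oxiran-2-yl]-5-{[(2R)-2-methylbutanoyl]oxymethyl}phenyl (2Z)-2-methylbut-2-enoate | C/C=C(/C)C(=O)Oc1cc(COC(=O)[C@H](C)CC)ccc1[C@]1(COC(C)=O)CO1 | target

**Step count and risks**
Total step count: 6. Longest linear sequence: 6 (1 → 4 → 5 → 12 → 14 → 17 → 19).

The three steps most likely to fail:

Step 3 (four operations in one pot; the second aryllithium and the formaldehyde trapping are the weak points). The fallback sets out from 5 and comes back at 11. Only the first exchange and the addition to 6 are run, and after aqueous quench 3-[4-bromo-2-(1-ethoxyethoxy)phenyl]oxetan-3-ol F1 is isolated. The benzylic carbon is then brought in by cross-coupling instead of a second aryllithium: Pd(OAc)2/Xantphos-catalysed methoxycarbonylation (CO 1 atm, MeOH, Et3N, 70 °C) gives methyl 3-(1-ethoxyethoxy)-4-(3-hydroxyoxetan-3-yl)benzoate F2. LiBH4 (THF, 0 °C → rt) reduces F2 to 11, which is taken on with PPTS/MeOH to 12.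

Step 4 (chemoselectivity of the Mitsunobu reaction next to a free phenol). The fallback sets out from 11, isolated by leaving out the PPTS/MeOH stage of step 3, and comes back at 14. Carbodiimide esterification with 13 (EDC·HCl, DMAP cat., CH2Cl2, 0 °C → rt) at the only reactive OH, the tertiary one being inert, gives [3-(1-ethoxyethoxy)-4-(3-hydroxyoxetan-3-yl)phenyl]methyl (2R)-2-methylbutanoate F3. PPTS, MeOH, rt then removes the acetal and gives 14.

Step 6 (the proposed new step; risks are background opening by adventitious HBr, acetylation or ionisation at the tertiary alcohol, low enantioselectivity, and acyl migration during closure). The fallback uses known chemistry, sets out from 17 and comes back at 18. The established chiral-squaramide-catalysed (or chiral-phosphoric-acid-catalysed) desymmetrising opening of the oxetane with Me3SiBr (t-BuOMe, −78 °C) gives 2-[(2S)-1-bromo-2-hydroxy-3-(trimethylsilyloxy)propan-2-yl]-5-{[(2R)-2-methylbutanoyl]oxymethyl}phenyl (2Z)-2-methylbut-2-enoate F4. Work-up with pH 5 citrate buffer frees the primary alcohol to give 2-[(2S)-1-bromo-2,3-dihydroxypropan-2-yl]-5-{[(2R)-2-methylbutanoyl]oxymethyl}phenyl (2Z)-2-methylbut-2-enoate F5. Selective acetylation of the primary OH (Ac2O, 2,4,6-collidine, CH2Cl2, −20 °C) gives 18, which is closed with Cs2CO3 as in the route to 19.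

**Further compounds**
F1 | step 3 | 3-[4-bromo-2-(1-ethoxyethoxy)phenyl]oxetan-3-ol | CCOC(C)Oc1cc(Br)ccc1C1(O)COC1
F2 | step 3 | methyl 3-(1-ethoxyethoxy)-4-(3-hydroxyoxetan-3-yl)benzoate | CCOC(C)Oc1cc(C(=O)OC)ccc1C1(O)COC1
F3 | step 4 | [3-(1-ethoxyethoxy)-4-(3-hydroxyoxetan-3-yl)phenyl]methyl (2R)-2-methylbutanoate | CC[C@@H](C)C(=O)OCc1ccc(C2(O)COC2)c(OC(C)OCC)c1
F4 | step 6 | 2-[(2S)-1-bromo-2-hydroxy-3-(trimethylsilyloxy)propan-2-yl]-5-{[(2R)-2-methylbutanoyl]oxymethyl}phenyl (2Z)-2-methylbut-2-enoate | C/C=C(/C)C(=O)Oc1cc(COC(=O)[C@H](C)CC)ccc1[C@](O)(CO[Si](C)(C)C)CBr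
F5 | step 6 | 2-[(2S)-1-bromo-2,3-dihydroxypropan-2-yl]-5-{[(2R)-2-methylbutanoyl]oxymethyl}phenyl (2Z)-2-methylbut-2-enoate | C/C=C(/C)C(=O)Oc1cc(COC(=O)[C@H](C)CC)ccc1[C@](O)(CO)CBr
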